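**Retrosynthetic overview**

1. The tetrahydrofuran is closed last through its C6–O bond: the C9 hydroxyl opens a 6,7-cis-epoxide at C6 (5-endo, inversion), which also frees the C7 hydroxyl. The epoxide comes from hydroxyl-directed epoxidation of a (6Z)-alkene, run with a chiral vanadium catalyst so that the same step resolves the racemate.
2. The (6Z)-alkene comes from a 6-yne; the C7–C8 bond is made by acetylide opening of a terminal epoxide.
3. The epoxy palmitate (C9/C10 threo, ester already on O10) comes from racemic diepoxybutane, an oct-7-enyl Grignard reagent (C11–C12 bond) and palmitoyl chloride.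
4. Ring order: the oxirane inherited from the diepoxide is opened in step 2; the 6,7-oxirane and then the tetrahydrofuran form in step 4. No protecting groups are used, and the two hydroxyls never have to be told apart.

Assumption: commercial (±)-diepoxybutane is the racemic 2R,3R/2S,3S pair without the meso isomer, and the enantiomer of the bishydroxamic acid ligand is chosen to match the (9R,10R) alcohol.

**Route**

Step 1
Reactants: 1 8-bromooct-1-ene; 2 (±)-1,2:3,4-diepoxybutane (racemic 2R,3R/2S,3S pair); 3 palmitoyl chloride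
Product: 6 racemic (2R,3R)-1,2-epoxydodec-11-en-3-yl palmitate, via oct-7-enylmagnesium bromide 4 (not isolated), via bromomagnesium epoxy alkoxide 5 (not isolated)
Conditions: Mg, THF, rt; CuI (10 mol %), 2 (3 equiv), THF, −40 to −20 °C; then 3 (1.05 equiv), −20 to 0 °C
Reagents that add atoms: none
Why: Copper-catalysed Grignard opening of a terminal epoxide (SN2 at the CH2 terminus, so both carbinol centres of the C2-symmetric diepoxide keep their configuration and the threo C9/C10 relation is inherited from 2), followed by O-acylation of the magnesium alkoxide with the acid chloride; the threefold excess of 2 suppresses double opening.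

Step 2
Reactants: 6 racemic (2R,3R)-1,2-epoxydodec-11-en-3-yl palmitate; 7 hept-1-yne
Product: 9 racemic (9R,10R)-9-hydroxynonadec-18-en-6-yn-10-yl palmitate, via hept-1-ynyllithium 8 (not isolated)
Conditions: 7 (1.5 equiv), n-BuLi, THF, −78 °C; BF3·OEt2 (1.5 equiv); then 6, −78 °C; NH4Cl (aq) at −78 °C
Reagents that add atoms: none
Why: Yamaguchi-type alkynylation, in which the acetylide 8 activated by BF3 opens the epoxide only at its unsubstituted carbon at −78 °C, so C9 is untouched and the palmitate is neither attacked nor shifted before the cold quench.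

Step 3
Reactants: 9 racemic (9R,10R)-9-hydroxynonadec-18-en-6-yn-10-yl palmitate
Product: 10 racemic (6Z,9R,10R)-9-hydroxynonadeca-6,18-dien-10-yl palmitate
Conditions: H2 (1 atm, stopped after 1.0 equiv), Pd/CaCO3 poisoned with Pb(OAc)2, quinoline, EtOAc, rt
Reagents that add atoms: none
Why: Lindlar semi-hydrogenation, in which syn delivery of one equivalent of H2 on the lead-poisoned palladium surface gives the Z-alkene and the internal alkyne is taken up much faster than the terminal alkene.

Step 4
Reactants: 10 racemic (6Z,9R,10R)-9-hydroxynonadeca-6,18-dien-10-yl palmitate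
Product: 12 (1R)-1-[(2R,4S,5S)-4-hydroxy-5-pentyloxolan-2-yl]dec-9-en-1-yl hexadecanoate (target), via epoxy alcohol 11 (not isolated)
Conditions: VO(OiPr)3 (2 mol %), trans-cyclohexane-1,2-diamine-derived bishydroxamic acid ligand (4 mol %, the enantiomer matched to (9R,10R)-10), cumene hydroperoxide (0.55 equiv), toluene, 0 °C, to about 50 % conversion; then CSA (10 mol %), CH2Cl2, rt
Reagents that add atoms: cumene hydroperoxide, CC(C)(OO)c1ccccc1
Why: Proposed new method: kinetic-resolution epoxidation with ring closure, in which the C9 hydroxyl binds pentavalent vanadium and the bound hydroperoxide is delivered to the Z-alkene through a chair transition state where the cis substituent forces the oxygen onto the face 1,3-syn to the C9–O bond, the C2-symmetric bishydroxamate ligand opens only one face so that only the (9R,10R) enantiomer has substrate and ligand control matched and is epoxidised fast to the (6R,7S)-epoxide 11 (setting C7), whose C6 is then attacked by the C9 hydroxyl in an acid-assisted 5-endo SN2 opening with inversion (setting C6 as S and closing the ring), while the (9S,10S) alcohol stays behind; the closest known reaction types are the titanium tartrate kinetic resolution of secondary allylic alcohols by epoxidation and the vanadium bishydroxamic acid asymmetric epoxidation of achiral homoallylic alcohols, and to my knowledge neither has been run as a resolution of a secondary homoallylic alcohol coupled to tetrahydrofuran formation.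

**Compound list**

1 | 8-bromooct-1-ene | C=CCCCCCCBr | starting material
2 | (±)-1,2:3,4-diepoxybutane, racemic 2R,3R/2S,3S pair (2R,3R shown) | C1O[C@H]1[C@H]1CO1 | starting material
3 | palmitoyl chloride (hexadecanoyl chloride) | CCCCCCCCCCCCCCCC(=O)Cl | starting material
4 | oct-7-en-1-ylmagnesium bromide | C=CCCCCCC[Mg]Br | intermediate
5 | bromomagnesium alkoxide of racemic (2R,3R)-1,2-epoxydodec-11-en-3-ol (2R,3R shown) | C=CCCCCCCC[C@@H](O[Mg]Br)[C@H]1CO1 | intermediate
6 | racemic (2R,3R)-1,2-epoxydodec-11-en-3-yl palmitate (2R,3R shown) | C=CCCCCCCC[C@@H](OC(=O)CCCCCCCCCCCCCCC)[C@H]1CO1 | intermediate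
7 | hept-1-yne | CCCCCC#C | starting material
8 | hept-1-yn-1-yllithium | CCCCCC#C[Li] | intermediate
9 | racemic (9R,10R)-9-hydroxynonadec-18-en-6-yn-10-yl palmitate (9R,10R shown) | C=CCCCCCCC[C@@H](OC(=O)CCCCCCCCCCCCCCC)[C@H](O)CC#CCCCCC | intermediate
10 | racemic (6Z,9R,10R)-9-hydroxynonadeca-6,18-dien-10-yl palmitate (9R,10R shown) | C=CCCCCCCC[C@@H](OC(=O)CCCCCCCCCCCCCCC)[C@H](O)C/C=C\CCCCC | intermediate
11 | (6R,7S,9R,10R)-6,7-epoxy-9-hydroxynonadec-18-en-10-yl palmitate | C=CCCCCCCC[C@@H](OC(=O)CCCCCCCCCCCCCCC)[C@H](O)C[C@@H]1O[C@@H]1CCCCC | intermediate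
12 | (6S,7S,9R,10R)-6,9-epoxy-7-hydroxynonadec-18-en-10-yl palmitate, i.e. (1R)-1-[(2R,4S,5S)-4-hydroxy-5-pentyloxolan-2-yl]dec-9-en-1-yl hexadecanoate | C=CCCCCCCC[C@@H](OC(=O)CCCCCCCCCCCCCCC)[C@H]1C[C@H](O)[C@H](CCCCC)O1 | target

**Step count**

Total steps: 4. Longest linear sequence: 4 steps (1 → 6 → 9 → 10 → 12).

**Three steps most likely to fail**

Step 4 (the proposed new step). The selectivity factor may be too low, or turnover may be slow with the hindered carbinol. The fallback uses known chemistry, sets out from 6 and comes back at 12. Hydrolytic kinetic resolution of 6 with (S,S)-(salen)Co(OAc) (trivalent cobalt, 0.5 mol %) and water (0.55 equiv) leaves (2R,3R)-1,2-epoxydodec-11-en-3-yl palmitate F1, while the (2S,3S) epoxide is hydrolysed to (2S,3S)-1,2-dihydroxydodec-11-en-3-yl palmitate F2 and removed. F1 is taken through the conditions of steps 2 and 3 (with 8, then Lindlar hydrogenation) to (9R,10R)-9-hydroxynonadec-18-en-6-yn-10-yl palmitate F3 and (6Z,9R,10R)-9-hydroxynonadeca-6,18-dien-10-yl palmitate F4. F4 is epoxidised with achiral VO(acac)2 and t-BuOOH (hydroxyl-directed, 1,3-syn) and closed with CSA to 12 via 11.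

Step 2. The BF3-activated acetylide meets an epoxide that carries a neighbouring ester, so acyl participation or a 1,2-acyl shift to O9 could intervene. The fallback sets out from 2 and 7 and comes back at 10. The order of the two epoxide openings is reversed, so that no ester is present when BF3 is used and no terminal alkene when hydrogen is used. Acetylide 8 with BF3·OEt2 opens one oxirane of 2 (3 equiv) to racemic (2R,3R)-1,2-epoxyundec-5-yn-3-ol F5. Lindlar hydrogenation gives racemic (2R,3R,5Z)-1,2-epoxyundec-5-en-3-ol F6. Et3SiCl and imidazole give racemic (2R,3R,5Z)-1,2-epoxy-3-(triethylsilyloxy)undec-5-ene F7. Grignard reagent 4 with CuI opens the remaining oxirane to bromomagnesium (6Z,9R,10R)-9-(triethylsilyloxy)nonadeca-6,18-dien-10-olate F8, which is acylated in the flask with 3 to racemic (6Z,9R,10R)-9-(triethylsilyloxy)nonadeca-6,18-dien-10-yl palmitate F9. AcOH/THF/H2O removes the silyl group and gives 10.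

Step 3. The terminal alkene may be over-reduced, or Z-selectivity may be incomplete. The fallback sets out from 6 and comes back at 10 without alkyne 9 and without hydrogenation. Pentyllithium and CuBr·SMe2 give lithium dipentylcuprate F10. Syn-carbocupration of acetylene gives lithium di[(Z)-hept-1-enyl]cuprate F11. F11 opens the terminal epoxide of 6 at −40 °C in ether and gives 10 directly, with the Z geometry fixed by the carbocupration.

Further compounds
F1 | step 4 | (2R,3R)-1,2-epoxydodec-11-en-3-yl palmitate (single enantiomer) | C=CCCCCCCC[C@@H](OC(=O)CCCCCCCCCCCCCCC)[C@H]1CO1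
F2 | step 4 | (2S,3S)-1,2-dihydroxydodec-11-en-3-yl palmitate | C=CCCCCCCC[C@H](OC(=O)CCCCCCCCCCCCCCC)[C@@H](O)CO
F3 | step 4 | (9R,10R)-9-hydroxynonadec-18-en-6-yn-10-yl palmitate (single enantiomer) | C=CCCCCCCC[C@@H](OC(=O)CCCCCCCCCCCCCCC)[C@H](O)CC#CCCCCC
F4 | step 4 | (6Z,9R,10R)-9-hydroxynonadeca-6,18-dien-10-yl palmitate (single enantiomer) | C=CCCCCCCC[C@@H](OC(=O)CCCCCCCCCCCCCCC)[C@H](O)C/C=C\CCCCC
F5 | step 2 | racemic (2R,3R)-1,2-epoxyundec-5-yn-3-ol (2R,3R shown) | CCCCCC#CC[C@@H](O)[C@H]1CO1
F6 | step 2 | racemic (2R,3R,5Z)-1,2-epoxyundec-5-en-3-ol (2R,3R shown) | CCCCC/C=C\C[C@@H](O)[C@H]1CO1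
F7 | step 2 | racemic (2R,3R,5Z)-1,2-epoxy-3-(triethylsilyloxy)undec-5-ene (2R,3R shown) | CCCCC/C=C\C[C@@H](O[Si](CC)(CC)CC)[C@H]1CO1
F8 | step 2 | bromomagnesium (6Z,9R,10R)-9-(triethylsilyloxy)nonadeca-6,18-dien-10-olate, racemic (9R,10R shown) | C=CCCCCCCC[C@@H](O[Mg]Br)[C@H](O[Si](CC)(CC)CC)C/C=C\CCCCC
F9 | step 2 | racemic (6Z,9R,10R)-9-(triethylsilyloxy)nonadeca-6,18-dien-10-yl palmitate (9R,10R shown) | C=CCCCCCCC[C@@H](OC(=O)CCCCCCCCCCCCCCC)[C@H](O[Si](CC)(CC)CC)C/C=C\CCCCC
F10 | step 3 | lithium dipentylcuprate | [Li+].CCCCC[Cu-]CCCCC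
F11 | step 3 | lithium di[(Z)-hept-1-enyl]cuprate | [Cu-](/C=C\CCCCC)/C=C\CCCCC.[Li+]
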